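Remark: the SMILES holds no stereocentre. The methine carbon bears two identical 1H-indol-3-yl groups, so the target is achiral and "single enantiomer" calls for no stereochemical measure.

## Structural features

Trisindolal (6, C26H19N3O) is a tris(indol-3-yl)methane. One sp3 methine carbon (Cα) carries three 1H-indole rings, each bonded through its C3, and the only other substituent is a formyl group at C2 of one ring (ring A; the unsubstituted rings are B and B′). Rings B and B′ are constitutionally identical, so Cα is not a stereocentre, and the problem is one of connectivity and chemoselectivity only. The Cα–H bond is flanked by three enamine termini (N1–C2=C3–Cα) and is strongly hydridic, so oxidants tend to turn the compound into a tris(indolyl)methylium dye. Each Cα–C3 bond is acid-labile, because protonation at C3 allows retro-Friedel–Crafts loss and exchange of rings, which would erase the 2:1 pattern. The formyl carbon lies within six-ring distance of C2 of ring B (CHO–C2A–C3A–Cα–C3B–C2B), so acid also invites cyclodehydration to an indolo[3,2-b]carbazole skeleton, and the three free N–H groups rule out strong base without protection. The real difficulty is to place two identical rings and one different, acceptor-bearing ring on one crowded carbon without strong acid, and to reveal the aldehyde next to a hydridic C–H without touching that bond. The key step exploits the fact that Cα with rings B and B′ is a complete, symmetric di(indol-3-yl)methane unit: its Cα–H bonds are aligned with two N1–C2=C3 enamine systems, hydride loss gives a cation shared by both N1 atoms, and the one unique bond of the target, Cα–C3 of ring A, can then be made from two C–H bonds.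

## Logic of the disconnections

**6 ⇒ 5.**
- Bonds: no skeletal bond is cut. The C=O π bond at the C2 substituent of ring A is exchanged for a C–H and an O–H bond.
- Reason: a formyl group at C2 is conjugated with the N1–C2=C3 enamine and removes the nucleophilicity at C3 on which the bond to Cα depends, whereas a carbinol leaves it intact. A direct union at the aldehyde level would be shorter but could not be defended against an electrophile as stabilised as 4.
- Gain: the acid-sensitive pairing of formyl carbon and C2 of ring B exists only in the last flask.
- Demand: a neutral oxidant that takes the carbinol C–H in preference to the hydridic Cα–H.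

**5 ⇒ 2 + 3, through 4.**
- Bond: Cα–C3 of ring A, the only one of the three bonds at Cα that has no twin.
- In one sentence: the CH2 carbon of intact 3 is joined to C3–H of 2 by a dehydrogenative C–H/C–H coupling through cation 4. That sentence does not fit the plan most chemists would draw first, in which Cα starts as a carbonyl carbon on ring A and rings B and B′ are added to it.
- Reason: both carbons are donors in their native state (a hydridic C–H and an enamine carbon). A two-electron oxidation, not a leaving group or a carbonyl group, unites them, and the 2:1 ring pattern is inherited from the symmetry of 3 instead of being created.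
- Gain: a C26 triarylmethane falls into a purchased C17 piece that holds Cα and two rings, and a C9 piece one step from 1, with no protecting group.
- Demands: hydride abstraction from 3 must be complete before 2 enters. Cation 4 must persist as a stock of electrophile. C3 of 2 must win over O, N1 and the C2 positions of the 3-substituted rings. No strong acid may build up.

**2 ⇒ 1.**
- Bonds: the two C–H bonds at the carbinol carbon are traded for the C=O and C–O bonds of an ester; no C–C bond is cut.
- Reason: 2 is acid-sensitive and keeps badly, whereas 1 is a stable bulk chemical with the C2 carbon already in place.
- Gain: both ends of the route, 1 and 3, are purchased.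
- Demand: the hydride reduction must stop at the alcohol without hydrogenolysis of its C–O bond.

## Other disconnections considered

Alternative 1: (the first that comes to mind) cut both Cα–C3(B) and Cα–C3(B′).
- Forward key step: acid-catalysed double Friedel–Crafts condensation of ethyl 3-formyl-1H-indole-2-carboxylate A1 (from 1 by Vilsmeier–Haack formylation) with two equivalents of indole. This would give ethyl 3-[di(1H-indol-3-yl)methyl]-1H-indole-2-carboxylate A2, followed by reduction to 5 and oxidation to 6.
- The plan is sound, but it needs four steps against three.
- Cα has to be installed in a separate C1 operation on the least nucleophilic ring.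
- The azafulvenium ions that must form sit on the acceptor-substituted ring A, so a real acid and excess indole are required. Those are the conditions under which Cα–C3 bonds exchange.
- The chosen plan buys Cα and both B rings in one piece and makes a single bond in a nearly neutral medium.

Alternative 2: cut C2(A)–CHO.
- Forward key step: desymmetrising mono-C2–H formylation (Vilsmeier–Haack, or C2-lithiation/DMF after N-protection) of C3-symmetric tris(1H-indol-3-yl)methane A3, which is one step from indole and an orthoformate and holds 25 of the 26 carbons.
- The three rings are equivalent and electronically insulated by Cα. The first formyl group would therefore deactivate only its own ring, and the outcome would be statistical.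
- Electrophiles attack a 3-substituted indole at C3 first. The ipso σ-complex of A3 can undergo the 1,2-shift to C2, but it can also expel Cα as a highly stabilised cation, which cleaves the skeleton.
- The lithiation variant needs three N-protecting groups and competes with deprotonation at Cα–H.
- The chosen plan fixes the difference between the rings by construction.

Alternative 3: cut the same bond Cα–C3(A) with both polarities reversed.
- Forward key step: Pd-catalysed deprotonative cross-coupling (diarylmethane C–H arylation, KN(SiMe3)2, Pd/NiXantphos type). The carbanion of bis{1-[(2-trimethylsilylethoxy)methyl]-1H-indol-3-yl}methane A4 would couple with 3-bromo-2-(1,3-dioxolan-2-yl)-1-[(2-trimethylsilylethoxy)methyl]-1H-indole A5 to give the fully protected triindolylmethane A6.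
- The coupling avoids acid and oxidant, but the strong base forces masking of three N–H groups and of the aldehyde, which brings the count to at least seven steps.
- Oxidative addition at a 3-bromide flanked by C2 and C4 substituents, and reductive elimination to a congested triarylmethane, are both sterically demanding.
- The unmasking is hazardous. Fluoride removal of the N-groups liberates formaldehyde beside free indoles, and acetal cleavage passes through an oxocarbenium ion within six-ring reach of C2 of ring B.
- The oxidative version makes the same bond with no protecting group.

Key step: step 2

## Route

Step 1
Reactants: 1 ethyl 1H-indole-2-carboxylate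
Product: 2 (1H-indol-2-yl)methanol
Conditions: LiAlH4 (1.5 equiv), THF, 0 °C → rt; H2O/aq NaOH work-up; used fresh
Reagents that add atoms: none
Why: Standard LiAlH4 reduction of an aromatic ester to the primary alcohol; the N–H is only deprotonated and is restored on work-up. The temperature is kept at or below rt so that the C–O bond of the indol-2-ylmethoxide is not hydrogenolysed.

Step 2
Reactants: 3 3,3'-diindolylmethane (di(1H-indol-3-yl)methane); 2 (1H-indol-2-yl)methanol
Product: 5 {3-[di(1H-indol-3-yl)methyl]-1H-indol-2-yl}methanol, via bis(1H-indol-3-yl)methylium DDQH salt 4 (not isolated)
Conditions: DDQ (1.0 equiv), 4 Å MS, MeCN, −20 °C, 3 added slowly; then 2 (1.3 equiv), −20 °C → rt; aq NaHCO3 work-up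
Reagents that add atoms: none
Why: This is a cross-dehydrogenative coupling (DDQ-mediated benzylic C–H arylation of a diarylmethane) run in cation-pool fashion. DDQ forms a charge-transfer complex with an indole ring of 3 and removes an electron and then hydrogen (net hydride) from the only sp3 C–H site, as in the DDQ side-chain oxidation of 3-alkylindoles, giving 4, a pentamethine-cyanine-type cation whose charge is shared by both N1 atoms and which should persist at −20 °C. Because 3 is dripped into the oxidant, free 3 does not accumulate beside 4, and because the single equivalent of DDQ is spent before 2 enters, neither 2 nor 5 meets an oxidant. C3 of 2, the enamine terminus of a 2-alkylindole, attacks Cα of 4, and the 3H-indolium σ-complex gives its C3 proton to DDQH−, which restores ring A and leaves DDQH2 as the only, weak, acid. This second half is the Friedel–Crafts alkylation by an alkylideneindoleninium ion that ends every tris(indolyl)methane synthesis. No ring is closed and no stereocentre arises, since Cα carries two identical indol-3-yl groups. Site selectivity rests on reversibility and on intrinsic reactivity: capture at O or N1 of 2 gives adducts that re-ionise to the stabilised cation, so only the C3 adduct, fixed by rearomatisation, should accumulate, and the free C3 of 2 should outrun the C2 positions of 3 and 5, which react only through dearomatised ipso adducts. The 2:1 ring pattern should not scramble, because both B rings arrive already bonded to Cα and no acid able to protonate an indole C3 is present.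

Step 3
Reactants: 5 {3-[di(1H-indol-3-yl)methyl]-1H-indol-2-yl}methanol
Product: 6 trisindolal, 3-[di(1H-indol-3-yl)methyl]-1H-indole-2-carbaldehyde
Conditions: activated MnO2 (10 equiv), CH2Cl2/THF, rt, N2, dark; filtration through Celite; Et3N-deactivated silica
Reagents that add atoms: none
Why: Heterogeneous MnO2 oxidation of a benzylic-type (indol-2-yl) carbinol is the standard access to indole-2-carbaldehydes; the alcohol binds to the oxide surface through oxygen, whereas Cα–H has no anchoring group and is shielded by three rings. The medium is neutral, so neither ring exchange at Cα nor cyclodehydration onto C2 of ring B is triggered, and no stereocentre is involved.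

## Compound list

1 | ethyl 1H-indole-2-carboxylate | CCOC(=O)c1cc2ccccc2[nH]1 | starting material
2 | (1H-indol-2-yl)methanol | OCc1cc2ccccc2[nH]1 | intermediate
3 | 3,3'-diindolylmethane (di(1H-indol-3-yl)methane) | C(c1c[nH]c2ccccc12)c1c[nH]c2ccccc12 | starting material
4 | 3-(1H-indol-3-ylmethylidene)-3H-indol-1-ium [bis(1H-indol-3-yl)methylium] 2,3-dichloro-5,6-dicyano-4-hydroxyphenolate | C(=C1C=[NH+]c2ccccc12)c1c[nH]c2ccccc12.[O-]c1c(Cl)c(Cl)c(O)c(C#N)c1C#N | intermediate
5 | {3-[di(1H-indol-3-yl)methyl]-1H-indol-2-yl}methanol | OCc1[nH]c2ccccc2c1C(c1c[nH]c2ccccc12)c1c[nH]c2ccccc12 | intermediate
6 | trisindolal, 3-[di(1H-indol-3-yl)methyl]-1H-indole-2-carbaldehyde (achiral) | O=Cc1[nH]c2ccccc2c1C(c1c[nH]c2ccccc12)c1c[nH]c2ccccc12 | target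

Total step count: 3. Longest linear sequence: 3 (1 → 2 → 5 → 6); purchased 3 enters in step 2.

## Least certain steps

**Step 2 (key step).** The most likely failure is consumption of the cation by the wrong donor.
- During the oxidation phase, 3 that is not yet oxidised can attack 4 through C2 (oligomerisation).
- Late in the capture phase, the Cα–H of 5, which is more hydridic than the CH2 of 3, can pass hydride to remaining 4 (disproportionation with loss of the methine hydrogen).
- The weak acid formed can also start ionisation of the carbinol group, followed by ring closure onto C2 of ring B.

The fallback sets out from 1 and comes back to the route at 5; it brings Cα in as a carbonyl carbon on ring A. Vilsmeier–Haack formylation of 1 (POCl3, DMF) should give ethyl 3-formyl-1H-indole-2-carboxylate F1. Acid-catalysed double Friedel–Crafts condensation of F1 with two equivalents of purchased indole should give ethyl 3-[di(1H-indol-3-yl)methyl]-1H-indole-2-carboxylate F2. LiAlH4 reduction of F2 then leads to 5.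

**Step 3.** The most likely failure is loss of chemoselectivity: oxidation at the triply activated Cα–H in competition with the carbinol, seen as development of dye colour. Retention of the tri-N–H product on the oxide surface is a second risk.

The fallback sets out from 5 and comes back at 6; it accepts the over-oxidation and repairs it. Exhaustive oxidation of 5 with DDQ (about 2.2 equiv, THF/MeCN) should take both the carbinol and the methine to the higher level. This gives 3-[(1H-indol-3-yl)(3H-indol-3-ylidene)methyl]-1H-indole-2-carbaldehyde F3, present in the flask in its N-protonated, carbenium-type form. Hantzsch ester then returns one hydride to Cα. It is a donor that reduces stabilised carbenium and iminium ions but leaves an unactivated aldehyde alone, so 6 results.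

**Step 1.** The most likely failure is hydrogenolysis of the C–O bond. The N-metalated alkoxyaluminate can expel oxygen with help from the ring nitrogen and be reduced further if the mixture warms. Acid-induced self-condensation of the product on silica or on storage is a second risk.

The fallback sets out from 1 and comes back at 2. Saponification of 1 (LiOH, THF/H2O) should give 1H-indole-2-carboxylic acid F4. F4 is then reduced with the electrophilic hydride BH3·THF (0 °C → rt). Under these conditions the ring nitrogen is not metalated and has no anionic push for C–O cleavage.

## Further compounds

F1 | step 2 | ethyl 3-formyl-1H-indole-2-carboxylate | CCOC(=O)c1[nH]c2ccccc2c1C=O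
F2 | step 2 | ethyl 3-[di(1H-indol-3-yl)methyl]-1H-indole-2-carboxylate | CCOC(=O)c1[nH]c2ccccc2c1C(c1c[nH]c2ccccc12)c1c[nH]c2ccccc12
F3 | step 3 | 3-[(1H-indol-3-yl)(3H-indol-3-ylidene)methyl]-1H-indole-2-carbaldehyde | O=Cc1[nH]c2ccccc2c1C(=C1C=Nc2ccccc12)c1c[nH]c2ccccc12
F4 | step 1 | 1H-indole-2-carboxylic acid | OC(=O)c1cc2ccccc2[nH]1
A1 | alternative 1 | ethyl 3-formyl-1H-indole-2-carboxylate | CCOC(=O)c1[nH]c2ccccc2c1C=O
A2 | alternative 1 | ethyl 3-[di(1H-indol-3-yl)methyl]-1H-indole-2-carboxylate | CCOC(=O)c1[nH]c2ccccc2c1C(c1c[nH]c2ccccc12)c1c[nH]c2ccccc12
A3 | alternative 2 | tris(1H-indol-3-yl)methane | C(c1c[nH]c2ccccc12)(c1c[nH]c2ccccc12)c1c[nH]c2ccccc12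
A4 | alternative 3 | bis{1-[(2-trimethylsilylethoxy)methyl]-1H-indol-3-yl}methane | C(c1cn(COCC[Si](C)(C)C)c2ccccc12)c1cn(COCC[Si](C)(C)C)c2ccccc12
A5 | alternative 3 | 3-bromo-2-(1,3-dioxolan-2-yl)-1-[(2-trimethylsilylethoxy)methyl]-1H-indole | Brc1c(C2OCCO2)n(COCC[Si](C)(C)C)c2ccccc12
A6 | alternative 3 | 3-(bis{1-[(2-trimethylsilylethoxy)methyl]-1H-indol-3-yl}methyl)-2-(1,3-dioxolan-2-yl)-1-[(2-trimethylsilylethoxy)methyl]-1H-indole | C(c1cn(COCC[Si](C)(C)C)c2ccccc12)(c1cn(COCC[Si](C)(C)C)c2ccccc12)c1c(C2OCCO2)n(COCC[Si](C)(C)C)c2ccccc12
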